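**Retrosynthetic overview**

1. Target 17 comes from its diallyl ether 16 by deallylation. 16 is cut at the diene C=C next to the isochromenone: Horner–Wadsworth–Emmons union of hydroxy enal 9 (oxolane fragment) with phosphonate 15 (isocoumarin fragment).
2. Oxolane ring: the array C3(OH)–C4H2–C5(H)(CH3)–O1 is, at the ketone level, a hydroacylation retron. The C3–C4 bond is therefore made by rhodium-catalysed addition of the formyl C–H of acyclic aldehyde 4 (future C3) across its isopropenyl ether O1–C5(CH3)=C4H2, giving ketone 5.
3. Aldehyde 4 comes in two steps from the benzyl ether of (S)-solketal 1. Opening the dioxolane ketal to the isopropenyl ether turns the three carbons of the protecting group into C5, C4 and the C5 methyl group; glycerol supplies O1, C2 (the only bought stereocenter), C3 and the side-chain carbon.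
4. Stereocenters: C2 from 1, C5 in the ring closure (cis to C2), C3 by hydride reduction of 5 from the face opposite both substituents (all-cis).
5. Isocoumarin fragment: chlorination and allylation of methyl orsellinate 10, then lateral lithiation, chloroacetylation and enol lactonisation, then Arbuzov reaction. Ring order: oxolane (step 3) and isochromenone lactone ring (step 9) in separate fragments; the benzene ring is bought.

Key step: step 3

The bisphosphine in step 3 is defined as the antipode matched with the C2 stereocenter of 4; the sense of induction is to be established in the first experiment.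

**Route**

Step 1
Reactants: 1 (4S)-4-[(benzyloxy)methyl]-2,2-dimethyl-1,3-dioxolane
Product: 3 (2R)-3-(benzyloxy)-2-(prop-1-en-2-yloxy)propan-1-ol, via trimethylsilyl ether 2 (not isolated)
Conditions: Me3SiOTf (1.3 equiv), i-Pr2NEt (2 equiv), CH2Cl2, −20 to 0 °C; then K2CO3 (1.5 equiv), MeOH, 0 °C; isolation on base-washed support, used at once
Reagents that add atoms: none
Why: Silyl-triflate-mediated ketal-to-enol-ether elimination, a known reaction of dioxolane ketals: the silyl group should go to the less hindered primary oxygen, the oxocarbenium ion left on the secondary oxygen loses a methyl proton to the amine to give the isopropenyl ether, and basic methanolysis of the O–Si bond frees the alcohol without acid, which would re-close the ketal; the stereocenter is untouched (S becomes R only through the priority change).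

Step 2
Reactants: 3 (2R)-3-(benzyloxy)-2-(prop-1-en-2-yloxy)propan-1-ol
Product: 4 (2S)-3-(benzyloxy)-2-(prop-1-en-2-yloxy)propanal
Conditions: SO3·pyridine, DMSO, i-Pr2NEt, CH2Cl2, 0 °C; aq. NaHCO3 work-up; used crude
Reagents that add atoms: none
Why: Parikh–Doering oxidation works in a basic, water-free medium, so the acid-labile enol ether should survive and the α-alkoxy aldehyde should keep its configuration.

Step 3
Reactants: 4 (2S)-3-(benzyloxy)-2-(prop-1-en-2-yloxy)propanal
Product: 5 (2S,5R)-2-[(benzyloxy)methyl]-5-methyloxolan-3-one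
Conditions: [Rh(cod)(Me-DuPhos)]BF4 (5 mol%) as the matched enantiomer, activated with H2 in acetone and purged with Ar before 4 is added; acetone, 25 °C
Reagents that add atoms: none
Why: Proposed new method: oxidative addition of the formyl C–H bond of 4 to the cationic monovalent rhodium bisphosphine gives an acyl hydride of trivalent rhodium, the isopropenyl ether binds, the hydride migrates to its oxygen-bearing carbon (C5), and the six-membered acyl–alkyl rhodacycle (Rh, C3, C2, O1, C5, C4) reductively eliminates the C3–C4 bond. The closest known reaction type is the rhodium-catalysed intramolecular hydroacylation of 4-substituted pent-4-enals to 3-substituted cyclopentanones, also known in enantioselective form with chiral bisphosphines; new here is the oxygen at position 3 of the chain, that is, an enol ether as the acceptor. The oxolane ring closes in a formal 5-endo-trig mode with respect to the C4=C5 bond, which is possible because the bond is made by reductive elimination from the metallacycle and not by direct attack on the alkene. The only new stereocenter, C5, is set when hydride is delivered to one face of the enol ether: the insertion is reversible, and the chair-like rhodacycle with the C2 benzyloxymethyl group and the C5 methyl group both equatorial (1,3-cis across O1) should be the one that eliminates, the matched ligand antipode reinforcing this bias. The step needs hydroacylation to win over decarbonylation, which binding of the enol ether and of the ether oxygens to rhodium should secure; it needs C4 and not C5 to bond to C3, which is secured because the other insertion could only lead to a four-membered ketone; and it needs C2 to keep its configuration, which the neutral, base-free medium secures.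

Step 4
Reactants: 5 (2S,5R)-2-[(benzyloxy)methyl]-5-methyloxolan-3-one
Product: 6 (2S,3S,5R)-2-[(benzyloxy)methyl]-5-methyloxolan-3-ol
Conditions: LiBH(s-Bu)3, THF, −78 °C; then H2O
Reagents that add atoms: none
Why: Substrate-controlled ketone reduction with a bulky trialkylborohydride: hydride should add to the face of the C3 carbonyl opposite to the cis C2 and C5 substituents, which puts the new C3 hydroxyl on their face (3S, all-cis).

Step 5
Reactants: 6 (2S,3S,5R)-2-[(benzyloxy)methyl]-5-methyloxolan-3-ol
Product: 7 (2S,3S,5R)-2-(hydroxymethyl)-5-methyloxolan-3-ol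
Conditions: H2 (1 atm), Pd/C (10% palladium on carbon), EtOAc, 25 °C
Reagents that add atoms: none
Why: Catalytic hydrogenolysis of a benzyl ether, run before any alkene is in the molecule; no stereocenter is involved.

Step 6
Reactants: 7 (2S,3S,5R)-2-(hydroxymethyl)-5-methyloxolan-3-ol
Product: 9 (2E)-3-[(2S,3S,5R)-3-hydroxy-5-methyloxolan-2-yl]prop-2-enal, via hydroxy aldehyde 8 (not isolated)
Conditions: TEMPO (10 mol%), PhI(OAc)2 (1.1 equiv), CH2Cl2, 25 °C; then Ph3P=CHCHO (1.3 equiv), 25 °C
Reagents that add atoms: (triphenylphosphoranylidene)acetaldehyde, O=CC=P(c1ccccc1)(c1ccccc1)c1ccccc1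
Why: TEMPO/PhI(OAc)2 oxidation is selective for the primary over the secondary alcohol, and Wittig olefination with the stabilised formyl ylide in the same flask should give the E enal while the epimerisable α-alkoxy aldehyde 8 is trapped as it forms, so C2 keeps its configuration.

Step 7
Reactants: 10 methyl 2,4-dihydroxy-6-methylbenzoate (methyl orsellinate)
Product: 11 methyl 3-chloro-4,6-dihydroxy-2-methylbenzoate
Conditions: SO2Cl2 (1.05 equiv), Et2O, 0 °C
Reagents that add atoms: sulfuryl chloride, O=S(=O)(Cl)Cl
Why: Electrophilic aromatic chlorination: of the two activated positions of 10, C5 (next to the methyl group, para to the hydrogen-bonded C2 hydroxyl) should react, as is known for 2,4-dihydroxy-6-alkylbenzoates with SO2Cl2, the position between the two hydroxyls being more crowded; any regioisomer is removed by crystallisation.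

Step 8
Reactants: 11 methyl 3-chloro-4,6-dihydroxy-2-methylbenzoate
Product: 12 methyl 3-chloro-2-methyl-4,6-bis(prop-2-en-1-yloxy)benzoate
Conditions: allyl bromide (2.5 equiv), K2CO3, DMF, 60 °C
Reagents that add atoms: allyl bromide, C=CCBr
Why: Williamson ether synthesis, with heat for the hydrogen-bonded hydroxyl next to the ester; allyl ethers are chosen because they survive the base, acid and heat of steps 9 to 11 and leave at the end under neutral conditions.

Step 9
Reactants: 12 methyl 3-chloro-2-methyl-4,6-bis(prop-2-en-1-yloxy)benzoate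
Product: 14 5-chloro-3-(chloromethyl)-6,8-bis(prop-2-en-1-yloxy)-1H-isochromen-1-one, via keto ester 13 (not isolated)
Conditions: LiN(i-Pr)2 (1.1 equiv), THF, −78 °C; ClCH2C(O)N(OMe)Me, −78 to −40 °C; 1 M HCl; then p-TsOH·H2O (cat.), toluene, 90 °C
Reagents that add atoms: 2-chloro-N-methoxy-N-methylacetamide, CON(C)C(=O)CCl
Why: Lateral lithiation of the o-toluate (a vinylogous ester enolate) and acylation with the Weinreb amide, whose chelated adduct keeps the chloro ketone masked until the acid quench, followed by acid-catalysed enol lactonisation (6-exo-trig attack of the benzylic enol oxygen on the ester), which closes the lactone ring of the isochromenone; no stereocenter is formed.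

Step 10
Reactants: 14 5-chloro-3-(chloromethyl)-6,8-bis(prop-2-en-1-yloxy)-1H-isochromen-1-one
Product: 15 diethyl {[5-chloro-1-oxo-6,8-bis(prop-2-en-1-yloxy)-1H-isochromen-3-yl]methyl}phosphonate
Conditions: P(OEt)3 (neat, excess), 130 °C
Reagents that add atoms: triethyl phosphite, CCOP(OCC)OCC
Why: Michaelis–Arbuzov reaction of an allylic-type primary chloride; the aryl chloride and the allyl ethers are inert at this temperature.

Step 11
Reactants: 9 (2E)-3-[(2S,3S,5R)-3-hydroxy-5-methyloxolan-2-yl]prop-2-enal; 15 diethyl {[5-chloro-1-oxo-6,8-bis(prop-2-en-1-yloxy)-1H-isochromen-3-yl]methyl}phosphonate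
Product: 16 5-chloro-3-{(1E,3E)-4-[(2S,3S,5R)-3-hydroxy-5-methyloxolan-2-yl]buta-1,3-dien-1-yl}-6,8-bis(prop-2-en-1-yloxy)-1H-isochromen-1-one
Conditions: 15 (1.3 equiv), NaN(SiMe3)2 (1.25 equiv), THF, −78 °C; then 9, −78 to 0 °C
Reagents that add atoms: none
Why: Horner–Wadsworth–Emmons olefination with a semi-stabilised phosphonate anion, which should give the new disubstituted alkene with E geometry; the free C3 hydroxyl of 9 is less acidic than the phosphonate and is tolerated, and the low temperature limits deprotonation of 9 at C2.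

Step 12
Reactants: 16 5-chloro-3-{(1E,3E)-4-[(2S,3S,5R)-3-hydroxy-5-methyloxolan-2-yl]buta-1,3-dien-1-yl}-6,8-bis(prop-2-en-1-yloxy)-1H-isochromen-1-one
Product: 17 5-chloro-6,8-dihydroxy-3-{(1E,3E)-4-[(2S,3S,5R)-3-hydroxy-5-methyloxolan-2-yl]buta-1,3-dien-1-yl}-1H-isochromen-1-one (CNP0086741.3)
Conditions: Pd(PPh3)4 (5 mol%), morpholine (10 equiv), THF, 25 °C; dilute acid work-up
Reagents that add atoms: none
Why: Palladium-catalysed deallylation (Tsuji–Trost type): zerovalent palladium ionises the two aryl allyl ethers, whose phenoxides are good leaving groups, and morpholine takes up the allyl groups, under neutral conditions that leave the diene, the lactone and the three stereocenters alone.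

**Compound list**

1 | (4S)-4-[(benzyloxy)methyl]-2,2-dimethyl-1,3-dioxolane (benzyl ether of (S)-solketal) | CC1(C)OC[C@H](COCc2ccccc2)O1 | starting material
2 | {[(2S)-3-(benzyloxy)-2-(prop-1-en-2-yloxy)propyl]oxy}trimethylsilane | C[Si](C)(C)OC[C@H](COCc1ccccc1)OC(C)=C | intermediate
3 | (2R)-3-(benzyloxy)-2-(prop-1-en-2-yloxy)propan-1-ol | OC[C@H](COCc1ccccc1)OC(C)=C | intermediate
4 | (2S)-3-(benzyloxy)-2-(prop-1-en-2-yloxy)propanal | O=C[C@H](COCc1ccccc1)OC(C)=C | intermediate
5 | (2S,5R)-2-[(benzyloxy)methyl]-5-methyloxolan-3-one (2,5-cis) | C[C@@H]1CC(=O)[C@H](COCc2ccccc2)O1 | intermediate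
6 | (2S,3S,5R)-2-[(benzyloxy)methyl]-5-methyloxolan-3-ol (all-cis) | C[C@@H]1C[C@H](O)[C@H](COCc2ccccc2)O1 | intermediate
7 | (2S,3S,5R)-2-(hydroxymethyl)-5-methyloxolan-3-ol | C[C@@H]1C[C@H](O)[C@H](CO)O1 | intermediate
8 | (2R,3S,5R)-3-hydroxy-5-methyloxolane-2-carbaldehyde | C[C@@H]1C[C@H](O)[C@H](C=O)O1 | intermediate
9 | (2E)-3-[(2S,3S,5R)-3-hydroxy-5-methyloxolan-2-yl]prop-2-enal | C[C@@H]1C[C@H](O)[C@H](/C=C/C=O)O1 | intermediate
10 | methyl 2,4-dihydroxy-6-methylbenzoate (methyl orsellinate) | COC(=O)c1c(C)cc(O)cc1O | starting material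
11 | methyl 3-chloro-4,6-dihydroxy-2-methylbenzoate | COC(=O)c1c(C)c(Cl)c(O)cc1O | intermediate
12 | methyl 3-chloro-2-methyl-4,6-bis(prop-2-en-1-yloxy)benzoate | COC(=O)c1c(C)c(Cl)c(OCC=C)cc1OCC=C | intermediate
13 | methyl 3-chloro-2-(3-chloro-2-oxopropyl)-4,6-bis(prop-2-en-1-yloxy)benzoate | COC(=O)c1c(CC(=O)CCl)c(Cl)c(OCC=C)cc1OCC=C | intermediate
14 | 5-chloro-3-(chloromethyl)-6,8-bis(prop-2-en-1-yloxy)-1H-isochromen-1-one | ClCc1cc2c(Cl)c(OCC=C)cc(OCC=C)c2c(=O)o1 | intermediate
15 | diethyl {[5-chloro-1-oxo-6,8-bis(prop-2-en-1-yloxy)-1H-isochromen-3-yl]methyl}phosphonate | CCOP(=O)(OCC)Cc1cc2c(Cl)c(OCC=C)cc(OCC=C)c2c(=O)o1 | intermediate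
16 | 5-chloro-3-{(1E,3E)-4-[(2S,3S,5R)-3-hydroxy-5-methyloxolan-2-yl]buta-1,3-dien-1-yl}-6,8-bis(prop-2-en-1-yloxy)-1H-isochromen-1-one | C[C@@H]1C[C@H](O)[C@H](/C=C/C=C/c2cc3c(Cl)c(OCC=C)cc(OCC=C)c3c(=O)o2)O1 | intermediate
17 | 5-chloro-6,8-dihydroxy-3-{(1E,3E)-4-[(2S,3S,5R)-3-hydroxy-5-methyloxolan-2-yl]buta-1,3-dien-1-yl}-1H-isochromen-1-one | C[C@@H]1C[C@H](O)[C@H](/C=C/C=C/c2cc3c(Cl)c(O)cc(O)c3c(=O)o2)O1 | target

**Step count and risks**

Total step count: 12. Longest linear sequence: 8 steps (steps 1, 2, 3, 4, 5, 6, 11, 12).

Steps most likely to fail: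

Step 3 (bears the label). What may go wrong: loss of carbon monoxide from the acyl rhodium hydride, which ends the catalysis as a rhodium carbonyl; consumption of the enol ether by the Lewis-acidic cationic metal; or delivery of hydride to the wrong face of the enol ether (2,5-trans ring). Fallback, known chemistry, setting out from 4 and coming back at 6: the oxolane is closed instead at C4–C5 by the aluminium-promoted 1,3 O-to-C rearrangement of a 4-methylene-1,3-dioxolane (Petasis–Ferrier type). Dilute aqueous acid removes the isopropenyl group of 4 and Pinnick oxidation (NaClO2, NaH2PO4, 2-methylbut-2-ene) gives (2S)-3-(benzyloxy)-2-hydroxypropanoic acid F1. Condensation with acetaldehyde dimethyl acetal (BF3·OEt2, Et2O) gives the cis dioxolanone (2S,5S)-5-[(benzyloxy)methyl]-2-methyl-1,3-dioxolan-4-one F2. Methylenation of the lactone carbonyl with Cp2TiMe2 (toluene, 65 °C) gives (2S,5S)-5-[(benzyloxy)methyl]-2-methyl-4-methylidene-1,3-dioxolane F3. i-Bu3Al (toluene, −78 to 0 °C) opens the acetal, re-closes through the enolate carbon and reduces the resulting ketone in the same flask, which should give the all-cis alcohol 6.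

Step 1. What may go wrong: ionisation of the ketal at the secondary instead of the primary C–O bond, or re-closure of hydroxy enol ether 3 to ketal 1 on contact with traces of acid during isolation. Fallback, setting out from 1 and coming back at 3: the isopropenyl ether is built by carbonyl methylenation of an acetate. Aqueous acetic acid removes the ketal to give (2R)-3-(benzyloxy)propane-1,2-diol F4. t-BuMe2SiCl and imidazole silylate the primary hydroxyl to give (2S)-1-(benzyloxy)-3-[(tert-butyldimethylsilyl)oxy]propan-2-ol F5. Ac2O and pyridine give (2S)-1-(benzyloxy)-3-[(tert-butyldimethylsilyl)oxy]propan-2-yl acetate F6. Cp2TiMe2 (toluene, 65 °C) converts the ester carbonyl into the enol ether {[(2S)-3-(benzyloxy)-2-(prop-1-en-2-yloxy)propyl]oxy}(tert-butyl)dimethylsilane F7. Bu4NF in THF then frees alcohol 3 under basic conditions.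

Step 11. What may go wrong: deprotonation of enal 9 at C2 by the phosphonate anion, with loss of the C2 configuration or elimination of the C3 hydroxyl, or incomplete E selectivity. Fallback, setting out from 7 and 14 and coming back at 16: the central C–C single bond of the diene is made by Stille coupling, with no basic carbanion. Kornblum oxidation of 14 (DMSO, NaHCO3, 90 °C) gives 5-chloro-1-oxo-6,8-bis(prop-2-en-1-yloxy)-1H-isochromene-3-carbaldehyde F8. Takai olefination (CrCl2, CHI3, THF) gives 5-chloro-3-[(E)-2-iodoethenyl]-6,8-bis(prop-2-en-1-yloxy)-1H-isochromen-1-one F9. Diol 7 is oxidised as in step 6 to aldehyde 8, which without isolation is treated with divalent chromium and the tin reagent (CrCl2, Bu3SnCHBr2, LiI, THF/DMF) to give (2S,3S,5R)-5-methyl-2-[(E)-2-(tributylstannyl)ethenyl]oxolan-3-ol F10. Coupling of F9 with F10 (Pd2(dba)3, AsPh3, N-methylpyrrolidone, 25 °C) should give 16 with both double bonds E.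

Further compounds
F1 | step 3 | (2S)-3-(benzyloxy)-2-hydroxypropanoic acid | OC(=O)[C@H](COCc1ccccc1)O
F2 | step 3 | (2S,5S)-5-[(benzyloxy)methyl]-2-methyl-1,3-dioxolan-4-one | C[C@@H]1OC(=O)[C@H](COCc2ccccc2)O1
F3 | step 3 | (2S,5S)-5-[(benzyloxy)methyl]-2-methyl-4-methylidene-1,3-dioxolane | C[C@@H]1OC(=C)[C@H](COCc2ccccc2)O1
F4 | step 1 | (2R)-3-(benzyloxy)propane-1,2-diol | OC[C@H](COCc1ccccc1)O
F5 | step 1 | (2S)-1-(benzyloxy)-3-[(tert-butyldimethylsilyl)oxy]propan-2-ol | CC(C)(C)[Si](C)(C)OC[C@H](COCc1ccccc1)O
F6 | step 1 | (2S)-1-(benzyloxy)-3-[(tert-butyldimethylsilyl)oxy]propan-2-yl acetate | CC(C)(C)[Si](C)(C)OC[C@H](COCc1ccccc1)OC(C)=O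
F7 | step 1 | {[(2S)-3-(benzyloxy)-2-(prop-1-en-2-yloxy)propyl]oxy}(tert-butyl)dimethylsilane | CC(C)(C)[Si](C)(C)OC[C@H](COCc1ccccc1)OC(C)=C
F8 | step 11 | 5-chloro-1-oxo-6,8-bis(prop-2-en-1-yloxy)-1H-isochromene-3-carbaldehyde | O=Cc1cc2c(Cl)c(OCC=C)cc(OCC=C)c2c(=O)o1
F9 | step 11 | 5-chloro-3-[(E)-2-iodoethenyl]-6,8-bis(prop-2-en-1-yloxy)-1H-isochromen-1-one | I/C=C/c1cc2c(Cl)c(OCC=C)cc(OCC=C)c2c(=O)o1
F10 | step 11 | (2S,3S,5R)-5-methyl-2-[(E)-2-(tributylstannyl)ethenyl]oxolan-3-ol | C[C@@H]1C[C@H](O)[C@H](/C=C/[Sn](CCCC)(CCCC)CCCC)O1
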